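**Retrosynthetic overview**

- Target: the all-trans dimer (upper unit 2R,3S,4S; lower unit (2R,3S)-afzelechin) joined C4→C8 of ring D. The strategy rests on the 5-deoxy ring A of the upper unit: apart from O7 (para to C4a) its only C–O bond is C8a–O1, so O1 can be inserted late between C8a and C2 of a 3-aryl-6-benzyloxyindan-1-one.
- Last stage: hydrogenolysis; C2–H and C3–OH from hydroboration of a flav-2-ene anti to the C4 aryl group; C2–aryl from Suzuki coupling of the lactone ketene acetal phosphate.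
- Lactone from the indanone by Baeyer–Villiger ring expansion. The indanone comes from rhodium-catalysed intramolecular 1,4-addition of a 2′-boryl chalcone, which sets C4 and avoids any acylium-type closure next to O7-benzyl and O1 of ring D.
- Chalcone from tetra-O-benzylafzelechin-8-carbaldehyde and 1-[5-(benzyloxy)-2-bromophenyl]ethanone.
- Ring order: lower-unit rings come intact from afzelechin; five-membered carbocycle (step 8); ring C of the upper unit by oxygen insertion (step 9); ring B attached in step 11.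

Key step: step 9

Assumption: the sense of induction of the Rh/MonoPhos cyclisation on this substrate is fixed by a trial run; the ligand antipode that furnishes the 3S epimer is the one used.
Assumption: (2R,3S)-afzelechin (1) and 1-(2-bromo-5-hydroxyphenyl)ethan-1-one (7) are taken as purchasable.

**Route**

Step 1
Reactants: 1 (2R,3S)-afzelechin
Product: 2 5,7,4′-tri-O-benzylafzelechin [(2R,3S)-5,7-bis(benzyloxy)-2-[4-(benzyloxy)phenyl]chroman-3-ol]
Conditions: BnBr (3.3 equiv), K2CO3, DMF, 0 °C → rt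
Reagents that add atoms: benzyl bromide, BrCc1ccccc1
Why: Williamson etherification with a carbonate base caps the three phenols and leaves the less acidic secondary 3-OH and both stereocentres untouched.

Step 2
Reactants: 2 5,7,4′-tri-O-benzylafzelechin
Product: 3 8-bromo-5,7,4′-tri-O-benzylafzelechin
Conditions: NBS (1.0 equiv), CH2Cl2, −78 °C → rt
Reagents that add atoms: N-bromosuccinimide, O=C1CCC(=O)N1Br
Why: Electrophilic aromatic bromination of the phloroglucinol-type ring D, which in 5,7-di-O-benzyl flavan-3-ols is known to go to C8 in preference to C6.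

Step 3
Reactants: 3 8-bromo-5,7,4′-tri-O-benzylafzelechin
Product: 4 8-bromo-3,5,7,4′-tetra-O-benzylafzelechin
Conditions: NaH, BnBr, DMF, 0 °C → rt
Reagents that add atoms: benzyl bromide, BrCc1ccccc1
Why: Williamson etherification of the secondary alkoxide; with every phenol capped no quinone methide can open ring C, so C2 should not epimerise.

Step 4
Reactants: 4 8-bromo-3,5,7,4′-tetra-O-benzylafzelechin
Product: 6 3,5,7,4′-tetra-O-benzylafzelechin-8-carbaldehyde, via aryllithium 5 (not isolated)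
Conditions: n-BuLi, THF, −78 °C; then DMF, −78 → 0 °C; H2O
Reagents that add atoms: n-butyllithium (lithium in 5 only), [Li]CCCC; N,N-dimethylformamide, CN(C)C=O
Why: Bromine–lithium exchange at the di-ortho-alkoxy position followed by formylation of the aryllithium with DMF places the aldehyde at C8 only.

Step 5
Reactants: 7 1-(2-bromo-5-hydroxyphenyl)ethan-1-one
Product: 8 1-[5-(benzyloxy)-2-bromophenyl]ethan-1-one
Conditions: BnBr, K2CO3, acetone, reflux
Reagents that add atoms: benzyl bromide, BrCc1ccccc1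
Why: Williamson etherification of the phenol; this ring later becomes ring A of the upper unit, with the oxygen para to the bromine-bearing carbon (future C4a).

Step 6
Reactants: 6 3,5,7,4′-tetra-O-benzylafzelechin-8-carbaldehyde; 8 1-[5-(benzyloxy)-2-bromophenyl]ethan-1-one
Product: 9 (E)-1-[5-(benzyloxy)-2-bromophenyl]-3-(3,5,7,4′-tetra-O-benzylafzelechin-8-yl)prop-2-en-1-one
Conditions: KOH, EtOH–THF, rt → 40 °C
Reagents that add atoms: none
Why: Claisen–Schmidt condensation of the methyl ketone with the non-enolisable aldehyde, which should give the E-enone by dehydration of the aldol under thermodynamic control.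

Step 7
Reactants: 9 the bromo chalcone
Product: 10 (E)-1-[5-(benzyloxy)-2-(4,4,5,5-tetramethyl-1,3,2-dioxaborolan-2-yl)phenyl]-3-(3,5,7,4′-tetra-O-benzylafzelechin-8-yl)prop-2-en-1-one
Conditions: B2pin2, PdCl2(dppf) (5 mol%), KOAc, 1,4-dioxane, 85 °C
Reagents that add atoms: bis(pinacolato)diboron, CC1(C)OB(OC1(C)C)B1OC(C)(C)C(C)(C)O1
Why: Miyaura borylation of the aryl bromide, whose oxidative addition is helped by the ortho acyl group, under acetate conditions that leave the enone and benzyl ethers alone.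

Step 8
Reactants: 10 the 2′-boryl chalcone
Product: 11 (3S)-6-(benzyloxy)-3-(3,5,7,4′-tetra-O-benzylafzelechin-8-yl)indan-1-one
Conditions: [RhCl(C2H4)2]2 (3 mol%), the appropriate MonoPhos enantiomer (7 mol%), aq. K3PO4, toluene, rt → 50 °C
Reagents that add atoms: none
Why: Rhodium-catalysed asymmetric intramolecular 1,4-addition of the arylboronate to the enone (Hayashi–Miyaura type), a known route from 2′-boryl chalcones to 3-arylindan-1-ones, closes the carbocycle under basic conditions, and the phosphoramidite-bound aryl–rhodium species is expected to deliver the aryl carbon to the re face of Cβ (ranking C8 of ring D > Cα > H) to set the S centre by catalyst control.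

Step 9
Reactants: 11 (3S)-6-(benzyloxy)-3-(3,5,7,4′-tetra-O-benzylafzelechin-8-yl)indan-1-one
Product: 12 (4S)-7-(benzyloxy)-4-(3,5,7,4′-tetra-O-benzylafzelechin-8-yl)chroman-2-one
Conditions: mCPBA (1.5–2 equiv), solid NaHCO3, CH2Cl2, 0 °C → rt, dark
Reagents that add atoms: 3-chloroperbenzoic acid, OOC(=O)c1cccc(Cl)c1
Why: Baeyer–Villiger oxidation: the peracid adds to the indanone carbonyl to give the Criegee adduct, and aryl carbon C7a shifts from C1 to the proximal peroxy oxygen with loss of 3-chlorobenzoate, as is known for 1-indanones going to 3,4-dihydrocoumarins. The six-membered lactone (ring C of the upper unit) therefore arises by ring expansion through a 1,2-shift, not by a cyclisation, and gains the O1–C8a and O1–C2 bonds in one event. No stereocentre is created; C3 of the indanone becomes C4 of the chromanone unchanged, since it is neither the migrating atom nor adjacent to the carbonyl. The step needs aryl-over-methylene migration, which the higher migratory aptitude of an aryl carbon over a primary CH2 should secure, and the carbonyl is meta to the benzyloxy group, so it is not deactivated by donor conjugation towards peracid addition. It also needs oxidation at the ketone rather than at the electron-rich arenes; the only free position of ring D (C6) is flanked by two benzyloxy groups, and the buffer, low temperature and small excess of peracid are chosen to keep hydroxylation there slow.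

Step 10
Reactants: 12 the chroman-2-one
Product: 13 (4S)-7-(benzyloxy)-4-(3,5,7,4′-tetra-O-benzylafzelechin-8-yl)-4H-chromen-2-yl diphenyl phosphate
Conditions: KN(SiMe3)2, (PhO)2P(O)Cl, HMPA, THF, −78 °C (base added to lactone and chlorophosphate)
Reagents that add atoms: diphenyl phosphorochloridate, O=P(Cl)(Oc1ccccc1)Oc1ccccc1
Why: Kinetic enolisation of the lactone at C3 and O-phosphorylation with the electrophile already present gives the ketene acetal phosphate, a known handle for cross-coupling of lactones, without touching C4.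

Step 11
Reactants: 13 the ketene acetal phosphate; 14 [3,4-bis(benzyloxy)phenyl]boronic acid
Product: 15 (4S)-7-(benzyloxy)-2-[3,4-bis(benzyloxy)phenyl]-4-(3,5,7,4′-tetra-O-benzylafzelechin-8-yl)-4H-chromene
Conditions: Pd(PPh3)4 (10 mol%), 2 M aq. Na2CO3, DME, 75 °C
Reagents that add atoms: none
Why: Suzuki–Miyaura coupling of the enol phosphate C–O bond with the arylboronic acid installs ring B at C2 and gives the flav-2-ene with the C4 centre unchanged.

Step 12
Reactants: 15 the flav-2-ene
Product: 17 hepta-O-benzyl dimer with free upper 3-OH [(2R,3S,4S)-7-(benzyloxy)-2-[3,4-bis(benzyloxy)phenyl]-4-(3,5,7,4′-tetra-O-benzylafzelechin-8-yl)chroman-3-ol], via alkylborane 16 (not isolated)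
Conditions: BH3·THF, THF, 0 °C → rt; then NaOH, H2O2, 0 °C → rt
Reagents that add atoms: borane (boron in 16 only), B; hydrogen peroxide, OO
Why: Hydroboration–oxidation of the cyclic enol ether puts boron on C3 (β to O1, away from the aryl-bearing C2) by syn addition on the face opposite the bulky C4 aryl group, and oxidation with retention gives 3-OH trans to both the C4 aryl and the C2 aryl (2,3-trans-3,4-trans).

Step 13
Reactants: 17 the hepta-O-benzyl dimer
Product: 18 target (CNP0322555.1)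
Conditions: H2 (1 atm), Pd(OH)2/C, THF–MeOH, rt
Reagents that add atoms: none
Why: Catalytic hydrogenolysis removes the seven benzyl ethers, while the ring C–O bonds and the C4–C8 bond are expected to survive as they do in benzylated proanthocyanidins.

**Compound list**

1 | (2R,3S)-afzelechin | Oc1ccc([C@H]2Oc3cc(O)cc(O)c3C[C@@H]2O)cc1 | starting material
2 | 5,7,4′-tri-O-benzylafzelechin | c5ccccc5COc1ccc([C@H]2Oc3cc(OCc5ccccc5)cc(OCc5ccccc5)c3C[C@@H]2O)cc1 | intermediate
3 | 8-bromo-5,7,4′-tri-O-benzylafzelechin | c5ccccc5COc1ccc([C@H]2Oc3c(Br)c(OCc5ccccc5)cc(OCc5ccccc5)c3C[C@@H]2O)cc1 | intermediate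
4 | 8-bromo-3,5,7,4′-tetra-O-benzylafzelechin | c5ccccc5COc1ccc([C@H]2Oc3c(Br)c(OCc5ccccc5)cc(OCc5ccccc5)c3C[C@@H]2OCc5ccccc5)cc1 | intermediate
5 | 8-lithio-3,5,7,4′-tetra-O-benzylafzelechin (not isolated) | c5ccccc5COc1ccc([C@H]2Oc3c([Li])c(OCc5ccccc5)cc(OCc5ccccc5)c3C[C@@H]2OCc5ccccc5)cc1 | intermediate
6 | 3,5,7,4′-tetra-O-benzylafzelechin-8-carbaldehyde | c5ccccc5COc1ccc([C@H]2Oc3c(C=O)c(OCc5ccccc5)cc(OCc5ccccc5)c3C[C@@H]2OCc5ccccc5)cc1 | intermediate
7 | 1-(2-bromo-5-hydroxyphenyl)ethan-1-one | CC(=O)c1cc(O)ccc1Br | starting material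
8 | 1-[5-(benzyloxy)-2-bromophenyl]ethan-1-one | CC(=O)c1cc(OCc2ccccc2)ccc1Br | intermediate
9 | (E)-1-[5-(benzyloxy)-2-bromophenyl]-3-(3,5,7,4′-tetra-O-benzylafzelechin-8-yl)prop-2-en-1-one | c5ccccc5COc1ccc([C@H]2Oc3c(/C=C/C(=O)c6cc(OCc5ccccc5)ccc6Br)c(OCc5ccccc5)cc(OCc5ccccc5)c3C[C@@H]2OCc5ccccc5)cc1 | intermediate
10 | (E)-1-[5-(benzyloxy)-2-(pinacolatoboryl)phenyl]-3-(3,5,7,4′-tetra-O-benzylafzelechin-8-yl)prop-2-en-1-one | c5ccccc5COc1ccc([C@H]2Oc3c(/C=C/C(=O)c6cc(OCc5ccccc5)ccc6B7OC(C)(C)C(C)(C)O7)c(OCc5ccccc5)cc(OCc5ccccc5)c3C[C@@H]2OCc5ccccc5)cc1 | intermediate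
11 | (3S)-6-(benzyloxy)-3-(3,5,7,4′-tetra-O-benzylafzelechin-8-yl)indan-1-one | c5ccccc5COc1ccc([C@H]2Oc3c([C@H]6CC(=O)c7cc(OCc5ccccc5)ccc76)c(OCc5ccccc5)cc(OCc5ccccc5)c3C[C@@H]2OCc5ccccc5)cc1 | intermediate
12 | (4S)-7-(benzyloxy)-4-(3,5,7,4′-tetra-O-benzylafzelechin-8-yl)chroman-2-one | c5ccccc5COc1ccc([C@H]2Oc3c([C@H]6CC(=O)Oc7cc(OCc5ccccc5)ccc76)c(OCc5ccccc5)cc(OCc5ccccc5)c3C[C@@H]2OCc5ccccc5)cc1 | intermediate
13 | (4S)-7-(benzyloxy)-4-(3,5,7,4′-tetra-O-benzylafzelechin-8-yl)-4H-chromen-2-yl diphenyl phosphate | c5ccccc5COc1ccc([C@H]2Oc3c([C@H]6C=C(OP(=O)(Oc8ccccc8)Oc8ccccc8)Oc7cc(OCc5ccccc5)ccc76)c(OCc5ccccc5)cc(OCc5ccccc5)c3C[C@@H]2OCc5ccccc5)cc1 | intermediate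
14 | [3,4-bis(benzyloxy)phenyl]boronic acid | OB(O)c1ccc(OCc2ccccc2)c(OCc2ccccc2)c1 | starting material
15 | (4S)-7-(benzyloxy)-2-[3,4-bis(benzyloxy)phenyl]-4-(3,5,7,4′-tetra-O-benzylafzelechin-8-yl)-4H-chromene | c5ccccc5COc1ccc([C@H]2Oc3c([C@H]6C=C(c8ccc(OCc5ccccc5)c(OCc5ccccc5)c8)Oc7cc(OCc5ccccc5)ccc76)c(OCc5ccccc5)cc(OCc5ccccc5)c3C[C@@H]2OCc5ccccc5)cc1 | intermediate
16 | C3-boryl flavan (BH2 on C3 and H on C2, both anti to the C4 aryl; not isolated) | c5ccccc5COc1ccc([C@H]2Oc3c([C@H]6[C@H](B)[C@@H](c8ccc(OCc5ccccc5)c(OCc5ccccc5)c8)Oc7cc(OCc5ccccc5)ccc76)c(OCc5ccccc5)cc(OCc5ccccc5)c3C[C@@H]2OCc5ccccc5)cc1 | intermediate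
17 | (2R,3S,4S)-7-(benzyloxy)-2-[3,4-bis(benzyloxy)phenyl]-4-(3,5,7,4′-tetra-O-benzylafzelechin-8-yl)chroman-3-ol | c5ccccc5COc1ccc([C@H]2Oc3c([C@H]6[C@H](O)[C@@H](c8ccc(OCc5ccccc5)c(OCc5ccccc5)c8)Oc7cc(OCc5ccccc5)ccc76)c(OCc5ccccc5)cc(OCc5ccccc5)c3C[C@@H]2OCc5ccccc5)cc1 | intermediate
18 | CNP0322555.1: upper unit (2R,3S,4S)-2-(3,4-dihydroxyphenyl)chroman-3,7-diol joined C4→C8 to (2R,3S)-afzelechin | Oc1ccc([C@H]2Oc3c(c(O)cc(O)c3[C@@H]3c4ccc(O)cc4O[C@H](c4ccc(O)c(O)c4)[C@H]3O)C[C@@H]2O)cc1 | target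

**Step count and risks**

Total steps: 13. Longest linear sequence: 12 (steps 1–4 and 6–13, from afzelechin).

Steps most likely to fail:

1. Step 9. The ketone is a slow Baeyer–Villiger substrate, so electrophilic oxidation of ring D at C6 and over-oxidation may outrun Criegee adduct formation. The fallback sets out from 11 and blocks that position. NBS (CH2Cl2, 0 °C) should brominate C6 of ring D to give (3S)-6-(benzyloxy)-3-(6-bromo-3,5,7,4′-tetra-O-benzylafzelechin-8-yl)indan-1-one F1. With ring D fully substituted the oxidation can be driven with excess mCPBA or buffered CF3CO3H to give (4S)-7-(benzyloxy)-4-(6-bromo-3,5,7,4′-tetra-O-benzylafzelechin-8-yl)chroman-2-one F2. Radical debromination (Bu3SnH, AIBN, toluene, 90 °C) then returns to the route at 12.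

2. Step 8. Insertion into the di-ortho-substituted, electron-rich β-aryl enone may be slow enough for protodeboronation to compete, and facial control may be incomplete, giving the C3 epimer. The fallback sets out from 9 and does not pass through 10. A palladium-catalysed asymmetric reductive Heck cyclisation (Pd(OAc)2, a MeO-BIPHEP-type bisphosphine with the antipode chosen as above, i-Pr2NEt as base and hydride donor, ethylene glycol, 100 °C) closes the same C3–C3a bond from the aryl bromide and comes back at 11.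

3. Step 10. The aryl-lactone enolate may open by E1cB loss of the phenoxide to a ketene before O-phosphorylation, and the ketene acetal phosphate may hydrolyse on isolation. The fallback sets out from 12 and avoids an enolate.
   - MeNH(OMe)·HCl/AlMe3 (CH2Cl2, 0 °C) opens the lactone to (3S)-3-[4-(benzyloxy)-2-hydroxyphenyl]-N-methoxy-N-methyl-3-(3,5,7,4′-tetra-O-benzylafzelechin-8-yl)propanamide F3.
   - Excess [3,4-bis(benzyloxy)phenyl]lithium F4, made from commercial 4-bromo-1,2-bis(benzyloxy)benzene and n-BuLi at −78 °C, converts the amide into (3S)-3-[4-(benzyloxy)-2-hydroxyphenyl]-1-[3,4-bis(benzyloxy)phenyl]-3-(3,5,7,4′-tetra-O-benzylafzelechin-8-yl)propan-1-one F5.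
   - Cyclodehydration of the hydroxy ketone (PPTS, toluene, 4 Å sieves, 80 °C) comes back to the route at 15, bypassing 13.

Further compounds
F1 | step 9 | (3S)-6-(benzyloxy)-3-(6-bromo-3,5,7,4′-tetra-O-benzylafzelechin-8-yl)indan-1-one | c5ccccc5COc1ccc([C@H]2Oc3c([C@H]6CC(=O)c7cc(OCc5ccccc5)ccc76)c(OCc5ccccc5)c(Br)c(OCc5ccccc5)c3C[C@@H]2OCc5ccccc5)cc1
F2 | step 9 | (4S)-7-(benzyloxy)-4-(6-bromo-3,5,7,4′-tetra-O-benzylafzelechin-8-yl)chroman-2-one | c5ccccc5COc1ccc([C@H]2Oc3c([C@H]6CC(=O)Oc7cc(OCc5ccccc5)ccc76)c(OCc5ccccc5)c(Br)c(OCc5ccccc5)c3C[C@@H]2OCc5ccccc5)cc1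
F0 | step 8 | none | none
F3 | step 10 | (3S)-3-[4-(benzyloxy)-2-hydroxyphenyl]-N-methoxy-N-methyl-3-(3,5,7,4′-tetra-O-benzylafzelechin-8-yl)propanamide | c5ccccc5COc1ccc([C@H]2Oc3c([C@@H](CC(=O)N(C)OC)c7ccc(OCc5ccccc5)cc7O)c(OCc5ccccc5)cc(OCc5ccccc5)c3C[C@@H]2OCc5ccccc5)cc1
F4 | step 10 | [3,4-bis(benzyloxy)phenyl]lithium | [Li]c1ccc(OCc2ccccc2)c(OCc2ccccc2)c1
F5 | step 10 | (3S)-3-[4-(benzyloxy)-2-hydroxyphenyl]-1-[3,4-bis(benzyloxy)phenyl]-3-(3,5,7,4′-tetra-O-benzylafzelechin-8-yl)propan-1-one | c5ccccc5COc1ccc([C@H]2Oc3c([C@@H](CC(=O)c8ccc(OCc5ccccc5)c(OCc5ccccc5)c8)c7ccc(OCc5ccccc5)cc7O)c(OCc5ccccc5)cc(OCc5ccccc5)c3C[C@@H]2OCc5ccccc5)cc1
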